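The constants are invented.

E cannot take more of Q than its own charge allows, 50.0% of the Q put in, so open a ledger on Q with that ceiling.

| flask | Q | J | E | remark | time |
|---|---|---|---|---|---|
| spring | 0.050 M | 1.50 equiv | 0.0250 M | one stirred flow tank at steady state, fed with the mixture as stated, mean residence time 4.0 d |  |
| noon | 0.050 M (fed, over 3.20 d) | 1.50 equiv | 0.0250 M | a stirred flask in which Q is dosed at a steady rate over 3.20 d without added volume, worked up at 4.0 d | 4.0 d |
| autumn | 0.050 M | 1.50 equiv | 0.0250 M | everything together in a closed stirred flask, run for 4.0 d | 4.0 d |
| winter | 0.050 M | 1.50 equiv (fed, over 3.20 d) | 0.0250 M | all but J at the start; J goes in evenly over 3.20 d, the run ends at 4.0 d | 4.0 d |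

    Q → D (k1 = 0.039 h⁻¹)
    J + D ⇌ J.D (K2 = 470 L mol⁻¹, k2 = 0.23 L mol⁻¹ h⁻¹)
    Q + E → Q.E (k3 = 1.8 L mol⁻¹ h⁻¹)
    D → X (k4 = 0.0074 h⁻¹)

- the stated concentrations are those of everything mixed, before any reaction; amounts are the same in each set-up
- the feed brings no volume worth counting
- run time (noon): 4.0 d

1. the set-up with the highest amount of D at the outlet or at the end, in percent of the Q put in ("none" if the first two lie within 2 percentage points) (spring / noon / autumn / winter / none)
2. amount of D at the outlet or at the end, in percent of the Q put in, spring
3. amount of D at the outlet or at the end, in percent of the Q put in, noon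
4. amount of D at the outlet or at the end, in percent of the Q put in, autumn
5. amount of D at the outlet or at the end, in percent of the Q put in, winter

Enter the fork first. Q leaves by two doors: by itself into D, or with E into Q.E. Take E at half its charge as a working level. The door to D then gets 63.4% of Q, and Q.E gets 36.6%, under the ceiling. Q lasts 16.3 h on average at that level.

D is a passing account, though. J, in excess, captures D in a pseudo-first-order step, and D also leaks to X. Define the drain time of D as one over the sum of these two rates, with J as charged: 1.69 d. Ignore the way back from J.D, which runs at 4.89 × 10⁻⁴ h⁻¹, far slower than capture.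

Now post the entries. In autumn, D filled through Q's lifetime and emptied through the drain time gives me 9.64%. In noon, D is made evenly over the dosing, each part late by Q's lifetime, which gives me 26.5%. Close the books in autumn as far as a reckoning with J as charged goes: capture runs at 2.33 times the leak to X, a ratio of rates for J at its charge, not a count of what stands at the end. I stop there, with no figures for spring or winter.

The forecast names noon, with 18.7% for spring, 26% for noon, 12.5% for autumn and 16% for winter, holding that “the set-up that makes D latest keeps the most”. Its autumn figure stands above mine.

The simulation gives noon as best, with 18.7% for spring, 23.8% for noon, 12.4% for autumn and 16.1% for winter.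

In autumn, D is made 2.69 times faster than it is used up at 0.494 d, but by 4.00 d it is made at 0.0898 of the rate of its use, and that run spans 2.37 drain times. In noon, dosing ends 0.800 d before work-up, 0.473 of a drain time, and D reads 24.3% at 3.20 d and 23.8% at 4.00 d.

Now leave autumn standing until 6.0 d: reckoned by the drain time, its 12.4% comes down to 3.79%. That flask reads 5.35%.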